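**Strategy**

Chromene numbering is used (O1, C2–C4, C4a, C5–C8, C8a; ring A is the fused carbocycle, ring B the pendant enol ring on C2). Ring A holds the unit C8a–C8(Me2)–C7(=O)–C6(Me2), which is 2,2,4,4-tetramethylcyclobutane-1,3-dione with one acyl–CMe2 bond cut. The plan inserts a two-carbon lithium ynolate, C4a≡C5–OLi, into that bond: in one operation C4a joins C8a and C5 joins C6, closing ring A on an acyclic chain, made as a 1,1-dibromoalkene, that already carries C3 and C4 (set by an organocatalytic Michael addition) and a masked C2 aldehyde. Condensation with syncarpic acid then closes the pyran and sets C2 under thermodynamic control.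

Key step: step 5

Remark: syncarpic acid (15) is taken as a catalogue compound.

**Route**

Step 1
Reactants: 1 2-methylpropanal; 2 nitromethane
Product: 4 (E)-3-methyl-1-nitrobut-1-ene, via nitro alcohol 3 (not isolated)
Conditions: MeNO2 (3 equiv), KOt-Bu (5 mol%), THF/t-BuOH, 0 °C → rt; then (CF3CO)2O, Et3N, CH2Cl2, −10 → 0 °C
Reagents that add atoms: none
Why: Henry addition of nitromethane to the aldehyde followed by trifluoroacetylation and E1cB elimination should give the conjugated nitroalkene as its E isomer, which is strongly favoured thermodynamically.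

Step 2
Reactants: 5 4-methylpentanal; 4 (E)-3-methyl-1-nitrobut-1-ene
Product: 6 (2S,3S)-4-methyl-2-(2-methylpropyl)-3-(nitromethyl)pentanal
Conditions: (R)-2-[diphenyl(trimethylsilyloxy)methyl]pyrrolidine (10 mol%), 4-nitrophenol (10 mol%), toluene, 0 °C → rt; 5 in 1.5 equiv
Reagents that add atoms: none
Why: Asymmetric Michael addition under enamine catalysis: the E-enamine of 5 is shielded on one face by the CPh2(OSiMe3) group and adds to 4 through an acyclic synclinal transition state, which should set C4 (the aldehyde α-carbon, S) and C3 (the nitroalkene β-carbon, S) together as the syn pair, the R catalyst being chosen for this enantiomeric series by the established facial bias of the catalyst class.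

Step 3
Reactants: 6 (2S,3S)-4-methyl-2-(2-methylpropyl)-3-(nitromethyl)pentanal
Product: 7 (3S,4S)-1,1-dibromo-5-methyl-3-(2-methylpropyl)-4-(nitromethyl)hex-1-ene
Conditions: CBr4, PPh3, 2,6-lutidine, CH2Cl2, 0 °C
Reagents that add atoms: carbon tetrabromide, BrC(Br)(Br)Br
Why: Corey–Fuchs dibromo-olefination (Wittig reaction of Ph3P=CBr2 made from CBr4 and PPh3) runs under nearly neutral conditions, so the α-stereocentre C4 and the primary nitro group should be untouched, and the CBr2 carbon becomes C5.

Step 4
Reactants: 7 (3S,4S)-1,1-dibromo-5-methyl-3-(2-methylpropyl)-4-(nitromethyl)hex-1-ene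
Product: 9 (3S,4S)-1,1-dibromo-4-(dimethoxymethyl)-5-methyl-3-(2-methylpropyl)hex-1-ene, via sodium nitronate 8 (not isolated)
Conditions: NaOMe, MeOH, 0 °C; then added to H2SO4/MeOH, −40 °C → rt
Reagents that add atoms: methanol, CO
Why: Nef reaction in its acetal-forming variant: the nitronate 8 is O-protonated and solvolysed in cold methanolic acid and the C2 aldehyde is trapped at once as its dimethyl acetal, so that C3 never sits beside a free carbonyl group and the dibromoalkene is left alone.

Step 5
Reactants: 9 (3S,4S)-1,1-dibromo-4-(dimethoxymethyl)-5-methyl-3-(2-methylpropyl)hex-1-ene; 10 2,2,4,4-tetramethylcyclobutane-1,3-dione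
Product: 14 5-hydroxy-4-[(2S,3S)-1,1-dimethoxy-5-methyl-2-(propan-2-yl)hexan-3-yl]-2,2,6,6-tetramethylcyclohex-4-ene-1,3-dione, via lithium acetylide 11 (not isolated), via lithium ynolate 12 (not isolated), via acylketene enolate 13 (not isolated)
Conditions: n-BuLi (2.05 equiv), THF, −78 °C; LiOOt-Bu (from t-BuOOH and LiN(SiMe3)2), −78 → 0 °C; 10 (1.5 equiv), −78 °C → rt; AcOH (2 equiv), then pH 5 buffer
Reagents that add atoms: tert-butyl hydroperoxide (used as its lithium salt; supplies the oxygen on C5), CC(C)(C)OO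
Why: Proposed new method: Li/Br exchange and rearrangement (Corey–Fuchs) give acetylide 11, which LiOOt-Bu oxidises to ynolate 12; the ynolate carbon C4a adds to one carbonyl of 10 (C4a–C8a bond), the strained cyclobutanolate opens by retro-aldol cleavage of C8a–C6 to the acylketene enolate 13, and the enolate carbon C6 is then acylated by the ketene carbon C5 (C5–C6 bond) to give the stabilised enolate of ring A. The closest known reaction types are the addition of lithium ynolates to ketones and their tandem addition–Dieckmann sequences, the ring opening of 10 by alkoxides and organolithiums, the methoxide-induced conversion of 10 itself into hexamethylcyclohexane-1,3,5-trione (same enolate, C-acylation, six-membered trione closure), and, in topology, the Danheiser two-carbon insertion of alkynes into cyclobutenones. Ring A closes in the 6-(enolendo)-exo-dig mode. No stereocentre is formed, and C3 and C4 are spectators since neither is deprotonated under these conditions. The step needs carbon attack of the ynolate, ring opening of the cyclobutanolate ahead of collapse to an oxetenolate (the olefination manifold), and C- rather than O-acylation of the enolate; the strain and non-enolisable quaternary carbons of 10, the lithium counter-ion in THF and the stability of the triketone enolate are expected to secure these.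

Step 6
Reactants: 14 5-hydroxy-4-[(2S,3S)-1,1-dimethoxy-5-methyl-2-(propan-2-yl)hexan-3-yl]-2,2,6,6-tetramethylcyclohex-4-ene-1,3-dione; 15 syncarpic acid
Product: 18 ericifolione, via lactol 16 (not isolated), via alkylidene trione 17 (not isolated)
Conditions: 15 (1.2 equiv), ethylenediammonium diacetate (20 mol%), AcOH/H2O (4:1), 40 °C
Reagents that add atoms: none
Why: Acetal hydrolysis gives lactol 16, Knoevenagel condensation of its open aldehyde form with 15 gives alkylidene trione 17, and 6-exo-trig oxa-Michael addition of a ring A enol oxygen (the two are equivalent, so one constitution results) closes the pyran reversibly, so C2 should settle as the R epimer with ring B equatorial, trans to the pseudoaxial C4 isobutyl group (held axial by allylic strain against the C5 carbonyl) and cis to the axial C3 isopropyl group.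

**Compound list**

1 | 2-methylpropanal (isobutyraldehyde) | CC(C)C=O | starting material
2 | nitromethane | C[N+](=O)[O-] | starting material
3 | 3-methyl-1-nitrobutan-2-ol (racemic) | CC(C)C(O)C[N+](=O)[O-] | intermediate
4 | (E)-3-methyl-1-nitrobut-1-ene | CC(C)/C=C/[N+](=O)[O-] | intermediate
5 | 4-methylpentanal | CC(C)CCC=O | starting material
6 | (2S,3S)-4-methyl-2-(2-methylpropyl)-3-(nitromethyl)pentanal | CC(C)C[C@@H]([C@H](C(C)C)C[N+](=O)[O-])C=O | intermediate
7 | (3S,4S)-1,1-dibromo-5-methyl-3-(2-methylpropyl)-4-(nitromethyl)hex-1-ene | CC(C)C[C@@H]([C@H](C(C)C)C[N+](=O)[O-])C=C(Br)Br | intermediate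
8 | sodium nitronate of 7 (sodium salt of the aci-nitro form) | CC(C)C[C@@H]([C@H](C(C)C)C=[N+]([O-])[O-])C=C(Br)Br.[Na+] | intermediate
9 | (3S,4S)-1,1-dibromo-4-(dimethoxymethyl)-5-methyl-3-(2-methylpropyl)hex-1-ene | CC(C)C[C@@H]([C@H](C(C)C)C(OC)OC)C=C(Br)Br | intermediate
10 | 2,2,4,4-tetramethylcyclobutane-1,3-dione | CC1(C)C(=O)C(C)(C)C1=O | starting material
11 | [(3S,4S)-4-(dimethoxymethyl)-5-methyl-3-(2-methylpropyl)hex-1-yn-1-yl]lithium | CC(C)C[C@@H]([C@H](C(C)C)C(OC)OC)C#C[Li] | intermediate
12 | lithium (3S,4S)-4-(dimethoxymethyl)-5-methyl-3-(2-methylpropyl)hex-1-yn-1-olate | CC(C)C[C@@H]([C@H](C(C)C)C(OC)OC)C#CO[Li] | intermediate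
13 | ring-opened acylketene lithium enolate, O=C=C(R)–C(=O)–CMe2–C(OLi)=CMe2 with R = (2S,3S)-1,1-dimethoxy-5-methyl-2-(propan-2-yl)hexan-3-yl | CC(C)C[C@@H]([C@H](C(C)C)C(OC)OC)C(=C=O)C(=O)C(C)(C)C(O[Li])=C(C)C | intermediate
14 | 5-hydroxy-4-[(2S,3S)-1,1-dimethoxy-5-methyl-2-(propan-2-yl)hexan-3-yl]-2,2,6,6-tetramethylcyclohex-4-ene-1,3-dione | CC(C)C[C@@H]([C@H](C(C)C)C(OC)OC)C1=C(O)C(C)(C)C(=O)C(C)(C)C1=O | intermediate
15 | syncarpic acid (5-hydroxy-2,2,6,6-tetramethylcyclohex-4-ene-1,3-dione, enol form of 2,2,4,4-tetramethylcyclohexane-1,3,5-trione) | CC1(C)C(=O)C=C(O)C(C)(C)C1=O | starting material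
16 | (3S,4S)-2-hydroxy-6,6,8,8-tetramethyl-4-(2-methylpropyl)-3-(propan-2-yl)-3,4-dihydro-2H-chromene-5,7(6H,8H)-dione (both C2 epimers) | CC(C)C[C@@H]1C2=C(OC(O)[C@H]1C(C)C)C(C)(C)C(=O)C(C)(C)C2=O | intermediate
17 | 5-hydroxy-2,2,6,6-tetramethyl-4-[(2R,3S)-5-methyl-2-(propan-2-yl)-1-(3,3,5,5-tetramethyl-2,4,6-trioxocyclohexylidene)hexan-3-yl]cyclohex-4-ene-1,3-dione | CC(C)C[C@@H]([C@H](C(C)C)C=C1C(=O)C(C)(C)C(=O)C(C)(C)C1=O)C1=C(O)C(C)(C)C(=O)C(C)(C)C1=O | intermediate
18 | ericifolione, (2R,3S,4S)-2-(2-hydroxy-3,3,5,5-tetramethyl-4,6-dioxocyclohex-1-en-1-yl)-6,6,8,8-tetramethyl-4-(2-methylpropyl)-3-(propan-2-yl)-3,4-dihydro-2H-chromene-5,7(6H,8H)-dione | CC(C)C[C@@H]1C2=C(O[C@@H](C3=C(O)C(C)(C)C(=O)C(C)(C)C3=O)[C@H]1C(C)C)C(C)(C)C(=O)C(C)(C)C2=O | target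

**Step count and risks**

Total steps: 6. Longest linear sequence: 6 steps (1 → 4 → 6 → 7 → 9 → 14 → 18).

Steps most likely to fail:

1. Step 5 (proposed new method). The ynolate–diketone adduct may collapse to an oxetenolate and follow the olefination path, the enolate may be acylated on oxygen instead of carbon, or LiOt-Bu may intercept the acylketene. The fallback uses known chemistry, sets out from 9 and returns at 14. Compound 9 is converted into ynolate 12 as in step 5 and quenched with water, the usual fate of an ynolate in a Kowalski-type homologation, to give (3R,4S)-4-(dimethoxymethyl)-5-methyl-3-(2-methylpropyl)hexanoic acid F1. 1,1'-Carbonyldiimidazole in THF turns this into 1-[(3R,4S)-4-(dimethoxymethyl)-5-methyl-3-(2-methylpropyl)hexanoyl]-1H-imidazole F2. Separately, methanolysis of 10 (NaOMe, MeOH) gives methyl 2,2,4-trimethyl-3-oxopentanoate F3. Its lithium enolate (LiN(i-Pr)2, THF, −78 °C) is C-acylated by F2 to methyl (7R,8S)-8-(dimethoxymethyl)-2,2,4,4,9-pentamethyl-7-(2-methylpropyl)-3,5-dioxodecanoate F4. LiN(SiMe3)2 then closes ring A by Dieckmann attack of C4a on the ester to give 14. In this variant the C5–C6 and C4a–C8a bonds are made in two separate operations.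

2. Step 6. Alkylidene 17 may tautomerise to its dienol before ring closure, which would erase C3; the lactol may dehydrate to a 2H-pyran; or equilibration at C2 may stall. The fallback sets out from 14 (with 15) and returns at 18. Pyridinium p-toluenesulfonate in CH2Cl2 over molecular sieves closes 14 to (3S,4S)-2-methoxy-6,6,8,8-tetramethyl-4-(2-methylpropyl)-3-(propan-2-yl)-3,4-dihydro-2H-chromene-5,7(6H,8H)-dione F5. Syncarpic acid 15 is silylated with HN(SiMe3)2 to 2,2,6,6-tetramethyl-5-[(trimethylsilyl)oxy]cyclohex-4-ene-1,3-dione F6. Me3SiOTf (cat.) in CH2Cl2 at −78 °C then joins F6 to the anomeric carbon of F5 through the cyclic oxocarbenium ion (Mukaiyama-type substitution), which should give 18 without a free alkylidene intermediate. A C2 epimer, if formed, would be equilibrated with Et3N.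

3. Step 4. The hindered nitronate may solvolyse slowly, over-hydrolysis to the carboxylic acid may compete, and methoxide may dehydrobrominate the dibromoalkene. The fallback sets out from 7 and returns at 9. A reductive Nef reaction with aqueous TiCl3 buffered with NH4OAc gives (2S,3S)-5,5-dibromo-3-(2-methylpropyl)-2-(propan-2-yl)pent-4-enal F7. HC(OMe)3 and pyridinium p-toluenesulfonate in MeOH then convert F7 into 9.

Further compounds
F1 | step 5 | (3R,4S)-4-(dimethoxymethyl)-5-methyl-3-(2-methylpropyl)hexanoic acid | CC(C)C[C@@H]([C@H](C(C)C)C(OC)OC)CC(=O)O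
F2 | step 5 | 1-[(3R,4S)-4-(dimethoxymethyl)-5-methyl-3-(2-methylpropyl)hexanoyl]-1H-imidazole | CC(C)C[C@@H]([C@H](C(C)C)C(OC)OC)CC(=O)n1ccnc1
F3 | step 5 | methyl 2,2,4-trimethyl-3-oxopentanoate | COC(=O)C(C)(C)C(=O)C(C)C
F4 | step 5 | methyl (7R,8S)-8-(dimethoxymethyl)-2,2,4,4,9-pentamethyl-7-(2-methylpropyl)-3,5-dioxodecanoate | CC(C)C[C@@H]([C@H](C(C)C)C(OC)OC)CC(=O)C(C)(C)C(=O)C(C)(C)C(=O)OC
F5 | step 6 | (3S,4S)-2-methoxy-6,6,8,8-tetramethyl-4-(2-methylpropyl)-3-(propan-2-yl)-3,4-dihydro-2H-chromene-5,7(6H,8H)-dione (both C2 epimers) | CC(C)C[C@@H]1C2=C(OC(OC)[C@H]1C(C)C)C(C)(C)C(=O)C(C)(C)C2=O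
F6 | step 6 | 2,2,6,6-tetramethyl-5-[(trimethylsilyl)oxy]cyclohex-4-ene-1,3-dione | C[Si](C)(C)OC1=CC(=O)C(C)(C)C(=O)C1(C)C
F7 | step 4 | (2S,3S)-5,5-dibromo-3-(2-methylpropyl)-2-(propan-2-yl)pent-4-enal | CC(C)C[C@@H]([C@H](C(C)C)C=O)C=C(Br)Br
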